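**Retrosynthetic overview**
1. Target ⇐ (S)-3-butylphthalide, opened last by NaOH and cold mild acid; the free phenols and the saturated butyl chain ⇐ one hydrogenation of a tribenzylated 3-crotylphthalide.
2. 3-Crotyl ⇐ 3-allylphthalide (cross-metathesis with 2-butene); key C–C bond and stereocentre ⇐ Brown asymmetric allylboration of a methyl 2-formylbenzoate, the alkoxide lactonising onto the ester.
3. Formyl ester ⇐ aryl bromide (Suzuki vinylation, Lemieux–Johnson cleavage); the ester ⇐ the aldehyde that activated ether formation (Pinnick, MeI).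
4. Diaryl ether ⇐ SNAr of 2,4-bis(benzyloxy)-6-pentylphenol (olivetol: benzylation, Vilsmeier, Dakin) on 4-(benzyloxy)-2-bromo-6-fluorobenzaldehyde (3-bromo-5-fluorophenol: benzylation, LDA/DMF).
5. Rings: both benzene rings are bought; the only ring made is the γ-lactone, closed in the allylation step and opened in the last step.

Assumption: the target is the open-chain γ-hydroxy acid exactly as drawn, (S) at the carbinol carbon; numbers go to substrates, intermediates and products, while reagents are named but not numbered.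

**Route**

Step 1
Reactants: 1 olivetol (5-pentylbenzene-1,3-diol)
Product: 2 1,3-bis(benzyloxy)-5-pentylbenzene
Conditions: BnBr (2.3 equiv), K2CO3, DMF, 60 °C
Reagents that add atoms: benzyl bromide BrCc1ccccc1
Why: Williamson ether synthesis; both phenols are benzylated cleanly, and the benzyl ethers survive every later step until the final hydrogenation.

Step 2
Reactants: 2 1,3-bis(benzyloxy)-5-pentylbenzene
Product: 4 2,4-bis(benzyloxy)-6-pentylbenzaldehyde, via aryl iminium chloride 3 (not isolated)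
Conditions: POCl3 (1.5 equiv), DMF, 0 → 70 °C; then ice, aq. NaOH (pH 8)
Reagents that add atoms: N,N-dimethylformamide CN(C)C=O; water O
Why: Vilsmeier–Haack formylation; the chloroiminium ion attacks para to one ether oxygen and ortho to the other, next to the pentyl chain, in preference to the more crowded site between the two benzyloxy groups (minor isomer removed by chromatography), and hydrolysis of the iminium salt gives the aldehyde.

Step 3
Reactants: 4 2,4-bis(benzyloxy)-6-pentylbenzaldehyde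
Product: 6 2,4-bis(benzyloxy)-6-pentylphenol, via aryl formate 5 (not isolated)
Conditions: mCPBA (1.3 equiv), CH2Cl2, 0 °C → rt; then cat. K2CO3, MeOH, rt, Ar
Reagents that add atoms: mCPBA OOC(=O)c1cccc(Cl)c1
Why: Baeyer–Villiger (Dakin-type) oxidation; the electron-rich aryl group migrates to give the aryl formate, whose mild methanolysis frees the phenol without touching the benzyl ethers.

Step 4
Reactants: 7 3-bromo-5-fluorophenol
Product: 8 1-(benzyloxy)-3-bromo-5-fluorobenzene
Conditions: BnBr (1.1 equiv), K2CO3, acetone, reflux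
Reagents that add atoms: benzyl bromide BrCc1ccccc1
Why: Williamson ether synthesis on a simple phenol.

Step 5
Reactants: 8 1-(benzyloxy)-3-bromo-5-fluorobenzene
Product: 11 4-(benzyloxy)-2-bromo-6-fluorobenzaldehyde, via aryllithium 9 (not isolated), via lithium hemiaminolate 10 (not isolated)
Conditions: LDA (1.1 equiv), THF, −78 °C, 1 h; DMF (1.5 equiv), −78 °C; then 1 M HCl, 0 °C
Reagents that add atoms: N,N-dimethylformamide CN(C)C=O
Why: Directed ortho-lithiation; the amide base removes the most acidic ring proton, the one flanked by F and Br (no Br/Li exchange or aryne formation at −78 °C), and DMF formylates that carbon, para to the benzyloxy group.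

Step 6
Reactants: 6 2,4-bis(benzyloxy)-6-pentylphenol; 11 4-(benzyloxy)-2-bromo-6-fluorobenzaldehyde
Product: 12 4-(benzyloxy)-2-[2,4-bis(benzyloxy)-6-pentylphenoxy]-6-bromobenzaldehyde
Conditions: K2CO3 (2 equiv), degassed DMF, 90 °C, Ar
Reagents that add atoms: none
Why: SNAr; the phenoxide displaces the fluoride ortho to the formyl group through a Meisenheimer adduct, and fluoride leaves far faster than bromide, so the bromine is kept for the vinylation.

Step 7
Reactants: 12 4-(benzyloxy)-2-[2,4-bis(benzyloxy)-6-pentylphenoxy]-6-bromobenzaldehyde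
Product: 13 4-(benzyloxy)-2-[2,4-bis(benzyloxy)-6-pentylphenoxy]-6-bromobenzoic acid
Conditions: NaClO2, NaH2PO4, 2-methyl-2-butene (20 equiv), t-BuOH/THF/H2O, 0 °C → rt
Reagents that add atoms: sodium chlorite [Na+].[O-]Cl=O
Why: Pinnick oxidation; chlorous acid oxidises even this doubly ortho-substituted aldehyde, and 2-methyl-2-butene traps the HOCl that would otherwise chlorinate the electron-rich rings.

Step 8
Reactants: 13 4-(benzyloxy)-2-[2,4-bis(benzyloxy)-6-pentylphenoxy]-6-bromobenzoic acid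
Product: 14 methyl 4-(benzyloxy)-2-[2,4-bis(benzyloxy)-6-pentylphenoxy]-6-bromobenzoate
Conditions: MeI (1.5 equiv), K2CO3, DMF, rt
Reagents that add atoms: iodomethane CI
Why: SN2 O-alkylation of the carboxylate, which avoids a Fischer esterification at the hindered 2,6-disubstituted acyl carbon.

Step 9
Reactants: 14 methyl 4-(benzyloxy)-2-[2,4-bis(benzyloxy)-6-pentylphenoxy]-6-bromobenzoate
Product: 15 methyl 4-(benzyloxy)-2-[2,4-bis(benzyloxy)-6-pentylphenoxy]-6-vinylbenzoate
Conditions: vinylboronic acid pinacol ester (1.5 equiv), Pd(dppf)Cl2 (5 mol %), K2CO3, 1,4-dioxane/H2O (4:1), 90 °C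
Reagents that add atoms: vinylboronic acid pinacol ester C=CB1OC(C)(C)C(C)(C)O1
Why: Suzuki–Miyaura coupling; the aryl bromide ortho to the ester undergoes oxidative addition readily, and the hindered methyl ester resists the aqueous carbonate.

Step 10
Reactants: 15 methyl 4-(benzyloxy)-2-[2,4-bis(benzyloxy)-6-pentylphenoxy]-6-vinylbenzoate
Product: 17 methyl 4-(benzyloxy)-2-[2,4-bis(benzyloxy)-6-pentylphenoxy]-6-formylbenzoate, via diol 16 (not isolated)
Conditions: OsO4 (2 mol %), NaIO4 (4 equiv), 2,6-lutidine (2 equiv), 1,4-dioxane/H2O (3:1), rt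
Reagents that add atoms: osmium tetroxide O=[Os](=O)(=O)=O; sodium periodate [Na+].[O-]I(=O)(=O)=O
Why: Lemieux–Johnson oxidation; catalytic OsO4 dihydroxylates the styrene and periodate cleaves the diol as it forms, before it can lactonise, under conditions that spare the electron-rich arenes which ozone could attack.

Step 11
Reactants: 17 methyl 4-(benzyloxy)-2-[2,4-bis(benzyloxy)-6-pentylphenoxy]-6-formylbenzoate
Product: 20 (S)-3-allyl-5-(benzyloxy)-7-[2,4-bis(benzyloxy)-6-pentylphenoxy]isobenzofuran-1(3H)-one, via borinate 18 (not isolated), via hydroxy ester 19 (not isolated)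
Conditions: (−)-Ipc2BOMe [from (+)-α-pinene] (1.5 equiv), allylMgBr (1.4 equiv), Et2O, −78 °C → rt → −78 °C; add 17, −78 °C, 3 h; then 3 M NaOH, 30% H2O2, 0 °C → rt; cat. p-TsOH, CH2Cl2, rt to complete lactonisation
Reagents that add atoms: allylmagnesium bromide C=CC[Mg]Br, delivered as (−)-B-allyldiisopinocampheylborane C=CCB([C@@H]1C[C@@H]2C[C@H]([C@H]1C)C2(C)C)[C@@H]1C[C@@H]2C[C@H]([C@H]1C)C2(C)C
Why: Brown asymmetric allylboration (carbonyl allylation); allyl transfer through a chair Zimmerman–Traxler transition state from the (+)-α-pinene-derived reagent gives the (S)-homoallylic borinate, the sense established for benzaldehyde, and after oxidative cleavage the (S)-alcohol closes onto the ortho ester to the phthalide without touching the new stereocentre.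

Step 12
Reactants: 20 (S)-3-allyl-5-(benzyloxy)-7-[2,4-bis(benzyloxy)-6-pentylphenoxy]isobenzofuran-1(3H)-one
Product: 21 (S)-5-(benzyloxy)-7-[2,4-bis(benzyloxy)-6-pentylphenoxy]-3-[(E)-but-2-en-1-yl]isobenzofuran-1(3H)-one
Conditions: (Z)-but-2-ene (excess, condensed), Grubbs II (5 mol %), CH2Cl2, 40 °C, sealed tube
Reagents that add atoms: (Z)-but-2-ene C/C=C\C
Why: Olefin cross-metathesis; excess 2-butene converts the terminal allyl group into a crotyl group (mainly E; the Z isomer converges in step 13), completing the four-carbon chain away from the stereocentre.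

Step 13
Reactants: 21 (S)-5-(benzyloxy)-7-[2,4-bis(benzyloxy)-6-pentylphenoxy]-3-[(E)-but-2-en-1-yl]isobenzofuran-1(3H)-one
Product: 22 (S)-3-butyl-7-(2,4-dihydroxy-6-pentylphenoxy)-5-hydroxyisobenzofuran-1(3H)-one
Conditions: H2 (1 atm), 10% Pd/C, EtOAc/MeOH, rt
Reagents that add atoms: none
Why: Catalytic hydrogenation and hydrogenolysis; Pd/C saturates the alkene and cleaves the three benzyl ethers, while the benzylic lactone C–O bond and its stereocentre survive under neutral conditions at 1 atm.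

Step 14
Reactants: 22 (S)-3-butyl-7-(2,4-dihydroxy-6-pentylphenoxy)-5-hydroxyisobenzofuran-1(3H)-one
Product: 24 2-(2,4-dihydroxy-6-pentylphenoxy)-4-hydroxy-6-[(1S)-1-hydroxypentyl]benzoic acid, via tetrasodium salt 23 (not isolated)
Conditions: NaOH (6 equiv), degassed MeOH/H2O, 40 °C, Ar; then 0 °C, cold 0.5 M HCl to pH 3–4, fast extraction with cold EtOAc, evaporation below 10 °C
Reagents that add atoms: sodium hydroxide [Na+].[OH-]
Why: Saponification of the lactone by acyl–oxygen cleavage (BAc2), so the C–O bond at the stereocentre is never broken and (S) is retained; cold, weakly acidic work-up frees the hydroxy acid before it can relactonise.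

**Compound list**
1 | olivetol (5-pentylbenzene-1,3-diol) | CCCCCc1cc(O)cc(O)c1 | starting material
2 | 1,3-bis(benzyloxy)-5-pentylbenzene | CCCCCc1cc(OCc2ccccc2)cc(OCc2ccccc2)c1 | intermediate
3 | N-[2,4-bis(benzyloxy)-6-pentylbenzylidene]-N-methylmethanaminium chloride | CCCCCc1cc(OCc2ccccc2)cc(OCc2ccccc2)c1C=[N+](C)C.[Cl-] | intermediate
4 | 2,4-bis(benzyloxy)-6-pentylbenzaldehyde | CCCCCc1cc(OCc2ccccc2)cc(OCc2ccccc2)c1C=O | intermediate
5 | 2,4-bis(benzyloxy)-6-pentylphenyl formate | CCCCCc1cc(OCc2ccccc2)cc(OCc2ccccc2)c1OC=O | intermediate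
6 | 2,4-bis(benzyloxy)-6-pentylphenol | CCCCCc1cc(OCc2ccccc2)cc(OCc2ccccc2)c1O | intermediate
7 | 3-bromo-5-fluorophenol | Oc1cc(F)cc(Br)c1 | starting material
8 | 1-(benzyloxy)-3-bromo-5-fluorobenzene | Fc1cc(Br)cc(OCc2ccccc2)c1 | intermediate
9 | [4-(benzyloxy)-2-bromo-6-fluorophenyl]lithium | [Li]c1c(F)cc(OCc2ccccc2)cc1Br | intermediate
10 | lithium [4-(benzyloxy)-2-bromo-6-fluorophenyl](dimethylamino)methanolate (racemic) | [Li+].[O-]C(N(C)C)c1c(F)cc(OCc2ccccc2)cc1Br | intermediate
11 | 4-(benzyloxy)-2-bromo-6-fluorobenzaldehyde | O=Cc1c(F)cc(OCc2ccccc2)cc1Br | intermediate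
12 | 4-(benzyloxy)-2-[2,4-bis(benzyloxy)-6-pentylphenoxy]-6-bromobenzaldehyde | CCCCCc1cc(OCc2ccccc2)cc(OCc2ccccc2)c1Oc1cc(OCc2ccccc2)cc(Br)c1C=O | intermediate
13 | 4-(benzyloxy)-2-[2,4-bis(benzyloxy)-6-pentylphenoxy]-6-bromobenzoic acid | CCCCCc1cc(OCc2ccccc2)cc(OCc2ccccc2)c1Oc1cc(OCc2ccccc2)cc(Br)c1C(=O)O | intermediate
14 | methyl 4-(benzyloxy)-2-[2,4-bis(benzyloxy)-6-pentylphenoxy]-6-bromobenzoate | CCCCCc1cc(OCc2ccccc2)cc(OCc2ccccc2)c1Oc1cc(OCc2ccccc2)cc(Br)c1C(=O)OC | intermediate
15 | methyl 4-(benzyloxy)-2-[2,4-bis(benzyloxy)-6-pentylphenoxy]-6-vinylbenzoate | CCCCCc1cc(OCc2ccccc2)cc(OCc2ccccc2)c1Oc1cc(OCc2ccccc2)cc(C=C)c1C(=O)OC | intermediate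
16 | methyl 4-(benzyloxy)-2-[2,4-bis(benzyloxy)-6-pentylphenoxy]-6-(1,2-dihydroxyethyl)benzoate (racemic) | CCCCCc1cc(OCc2ccccc2)cc(OCc2ccccc2)c1Oc1cc(OCc2ccccc2)cc(C(O)CO)c1C(=O)OC | intermediate
17 | methyl 4-(benzyloxy)-2-[2,4-bis(benzyloxy)-6-pentylphenoxy]-6-formylbenzoate | CCCCCc1cc(OCc2ccccc2)cc(OCc2ccccc2)c1Oc1cc(OCc2ccccc2)cc(C=O)c1C(=O)OC | intermediate
18 | methyl 4-(benzyloxy)-2-[2,4-bis(benzyloxy)-6-pentylphenoxy]-6-[(1S)-1-(diisopinocampheylboryloxy)but-3-en-1-yl]benzoate | CCCCCc1cc(OCc2ccccc2)cc(OCc2ccccc2)c1Oc1cc(OCc2ccccc2)cc([C@@H](OB([C@@H]2C[C@@H]3C[C@H]([C@H]2C)C3(C)C)[C@@H]2C[C@@H]3C[C@H]([C@H]2C)C3(C)C)CC=C)c1C(=O)OC | intermediate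
19 | methyl 4-(benzyloxy)-2-[2,4-bis(benzyloxy)-6-pentylphenoxy]-6-[(1S)-1-hydroxybut-3-en-1-yl]benzoate | CCCCCc1cc(OCc2ccccc2)cc(OCc2ccccc2)c1Oc1cc(OCc2ccccc2)cc([C@@H](O)CC=C)c1C(=O)OC | intermediate
20 | (S)-3-allyl-5-(benzyloxy)-7-[2,4-bis(benzyloxy)-6-pentylphenoxy]isobenzofuran-1(3H)-one | CCCCCc1cc(OCc2ccccc2)cc(OCc2ccccc2)c1Oc1cc(OCc2ccccc2)cc2c1C(=O)O[C@H]2CC=C | intermediate
21 | (S)-5-(benzyloxy)-7-[2,4-bis(benzyloxy)-6-pentylphenoxy]-3-[(E)-but-2-en-1-yl]isobenzofuran-1(3H)-one | CCCCCc1cc(OCc2ccccc2)cc(OCc2ccccc2)c1Oc1cc(OCc2ccccc2)cc2c1C(=O)O[C@H]2C/C=C/C | intermediate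
22 | (S)-3-butyl-7-(2,4-dihydroxy-6-pentylphenoxy)-5-hydroxyisobenzofuran-1(3H)-one | CCCCCc1cc(O)cc(O)c1Oc1cc(O)cc2c1C(=O)O[C@H]2CCCC | intermediate
23 | tetrasodium salt of 2-(2,4-dihydroxy-6-pentylphenoxy)-4-hydroxy-6-[(1S)-1-hydroxypentyl]benzoic acid (carboxylate and three phenolates) | CCCCCc1cc([O-])cc([O-])c1Oc1cc([O-])cc([C@@H](O)CCCC)c1C([O-])=O.[Na+].[Na+].[Na+].[Na+] | intermediate
24 | 2-(2,4-dihydroxy-6-pentylphenoxy)-4-hydroxy-6-[(1S)-1-hydroxypentyl]benzoic acid (CNP0272660.1) | CCCCCc1cc(O)cc(O)c1Oc1cc(O)cc([C@@H](O)CCCC)c1C(=O)O | target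

**Totals**
Total steps: 14. Longest linear sequence: 12 (steps 1–3 and 6–14, from olivetol).

**Three steps most likely to fail, with fallbacks**

Step 6 (SNAr with a doubly ortho-substituted, oxidation-prone phenoxide). The fallback replaces SNAr by an ortho-carboxylate-assisted Ullmann ether synthesis and sets out from phenol 6. Bought 3,5-dibromophenol is benzylated (BnBr, K2CO3) to 1-(benzyloxy)-3,5-dibromobenzene F1. LDA (THF, −78 °C) removes the proton between the two bromines to give [4-(benzyloxy)-2,6-dibromophenyl]lithium F2, CO2 converts it into lithium 4-(benzyloxy)-2,6-dibromobenzoate F3, and acidification gives 4-(benzyloxy)-2,6-dibromobenzoic acid F4. Copper-mediated mono-coupling of F4 with one equivalent of 6 (Cu2O, K2CO3, pyridine/DMF, 110 °C) gives bromo acid 13, where the route is rejoined; the second bromide, now next to a bulkier and more electron-rich ring, reacts much more slowly. Compounds 8–12 are then not needed.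

Step 11 (enantioselectivity and clean lactonisation on a densely substituted 2-formylbenzoate). The fallback changes from a stoichiometric chiral allylborane with a closed transition state to a catalytic chiral Lewis acid with an allylstannane and an open transition state. It sets out from aldehyde 17: Keck allylation with allyltributylstannane, (S)-BINOL/Ti(OiPr)4 (10 mol %), 4 Å MS, CH2Cl2, −20 °C gives hydroxy ester 19 (same (S) sense as for benzaldehyde; ee to be checked by chiral HPLC). Cat. p-TsOH then closes 19 to phthalide 20, where the route is rejoined; no compound outside the list is made (none F0).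

Step 14 (the free γ-hydroxy acid relactonises under acid, and the triphenol is air-sensitive in base). The fallback unveils the acid by neutral hydrogenolysis instead of acidifying a carboxylate, and sets out from 21. KOH (aq. THF/MeOH, Ar) opens the lactone to potassium 4-(benzyloxy)-2-[2,4-bis(benzyloxy)-6-pentylphenoxy]-6-[(1S,3E)-1-hydroxypent-3-en-1-yl]benzoate F5. BnBr in DMF at rt alkylates the carboxylate to benzyl 4-(benzyloxy)-2-[2,4-bis(benzyloxy)-6-pentylphenoxy]-6-[(1S,3E)-1-hydroxypent-3-en-1-yl]benzoate F6, which is used at once. Hydrogenation of F6 (H2, Pd/C, EtOAc, rt) removes all four benzyl groups and saturates the alkene, giving target 24 directly after filtration and cold evaporation; steps 13 and 14 are bypassed.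

**Further compounds**
F1 | step 6 | 1-(benzyloxy)-3,5-dibromobenzene | Brc1cc(Br)cc(OCc2ccccc2)c1
F2 | step 6 | [4-(benzyloxy)-2,6-dibromophenyl]lithium | [Li]c1c(Br)cc(OCc2ccccc2)cc1Br
F3 | step 6 | lithium 4-(benzyloxy)-2,6-dibromobenzoate | [Li+].[O-]C(=O)c1c(Br)cc(OCc2ccccc2)cc1Br
F4 | step 6 | 4-(benzyloxy)-2,6-dibromobenzoic acid | OC(=O)c1c(Br)cc(OCc2ccccc2)cc1Br
F0 | step 11 | none | none
F5 | step 14 | potassium 4-(benzyloxy)-2-[2,4-bis(benzyloxy)-6-pentylphenoxy]-6-[(1S,3E)-1-hydroxypent-3-en-1-yl]benzoate | CCCCCc1cc(OCc2ccccc2)cc(OCc2ccccc2)c1Oc1cc(OCc2ccccc2)cc([C@@H](O)C/C=C/C)c1C(=O)[O-].[K+]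
F6 | step 14 | benzyl 4-(benzyloxy)-2-[2,4-bis(benzyloxy)-6-pentylphenoxy]-6-[(1S,3E)-1-hydroxypent-3-en-1-yl]benzoate | CCCCCc1cc(OCc2ccccc2)cc(OCc2ccccc2)c1Oc1cc(OCc2ccccc2)cc([C@@H](O)C/C=C/C)c1C(=O)OCc1ccccc1
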